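## Retrosynthetic overview

1. Numbering: the core is 2,9-dioxabicyclo[3.3.1]nona-3,7-diene (C-1 ketal carbon, O-2, C-3=C-4 enol ether, C-5 bridgehead CH, C-6, C-7=C-8, O-9); ring A is O-2/C-3/C-4/C-5/O-9/C-1, ring B is C-1/O-9/C-5/C-6/C-7/C-8; the side chain is C-1′ to C-9′ (C-2′ on C-3, ketone at C-3′). The C-3′ ketone is unmasked last from silyl ether 29, so that C-2′ stays non-acidic and the enol ether can only form toward C-4.
2. Key disconnection: the C-4–C-5 and O-9–C-1 bonds of 29 lead back to the monocyclic 1,3-dioxin-4-one aldehyde 26. Forward, one acid-triggered cascade closes ring B (O-9–C-1), then ring A (C-4–C-5), and expels CO2.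
3. Enabling feature: C-1 is a ketal carbon that carries both the enol-ether oxygen O-2 (on C-3=C-4) and the bridging oxygen O-9 (on C-5). A dioxinone is this same O-vinyl ketal with CO2 held between C-4 and C-1 as a traceless activating tether, and the Z C-7=C-8 bond folds the aldehyde carbon (future C-5) back over C-1.
4. Dioxinone 25 comes from the acylketene of tert-butyl β-keto ester 15 and Z-enone 23 by [4+2] addition at the ketone C=O.
5. 15 comes from auxiliary-controlled alkylation (C-4′) and syn-aldol (C-2′); 23 comes from methyl (R)-3-hydroxy-2-methylpropanoate (C-6) by Z-selective olefination.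

Key step: step 16

Remark: 15 is used as a mixture at the carbon between its two carbonyl groups, and 25 and 26 as mixtures at the dioxinone ketal carbon; these centres become planar in steps 14 and 16, so the mixtures converge.

## Route

Step 1
Reactants: 1 (E)-2-methylpent-2-enal
Product: 2 (E)-2-methylpent-2-en-1-ol
Conditions: NaBH4, CeCl3·7H2O, MeOH, 0 °C
Reagents that add atoms: none
Why: Luche reduction delivers hydride 1,2 to the enal and leaves the trisubstituted E alkene untouched.

Step 2
Reactants: 2 (E)-2-methylpent-2-en-1-ol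
Product: 3 (E)-1-bromo-2-methylpent-2-ene
Conditions: PBr3, Et2O, 0 °C
Reagents that add atoms: phosphorus tribromide, BrP(Br)Br
Why: Substitution of a primary allylic alcohol by PBr3 should give the primary allylic bromide by direct displacement, without allylic shift or loss of the E geometry.

Step 3
Reactants: 4 (S)-4-benzyl-3-propanoyl-1,3-oxazolidin-2-one; 3 (E)-1-bromo-2-methylpent-2-ene
Product: 6 (S)-4-benzyl-3-[(2R,4E)-2,4-dimethylhept-4-enoyl]-1,3-oxazolidin-2-one, via sodium Z-enolate of the propanoyl imide 5 (not isolated)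
Conditions: NaN(SiMe3)2, THF, −78 °C; then 3, −78 → −40 °C
Reagents that add atoms: none
Why: Evans asymmetric alkylation, in which the chelated Z-enolate is alkylated on the face away from the benzyl group, sets the (R) centre that becomes C-4′.

Step 4
Reactants: 6 (S)-4-benzyl-3-[(2R,4E)-2,4-dimethylhept-4-enoyl]-1,3-oxazolidin-2-one
Product: 7 (2R,4E)-2,4-dimethylhept-4-en-1-ol
Conditions: LiBH4, EtOH (1 equiv), Et2O, 0 °C
Reagents that add atoms: none
Why: Reductive cleavage of the N-acyl oxazolidinone at the exocyclic carbonyl gives the primary alcohol without touching the α-centre.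

Step 5
Reactants: 7 (2R,4E)-2,4-dimethylhept-4-en-1-ol
Product: 8 (2R,4E)-2,4-dimethylhept-4-enal
Conditions: Dess–Martin periodinane, pyridine, CH2Cl2, 0 °C → rt
Reagents that add atoms: none
Why: Buffered Dess–Martin oxidation should give the α-methyl aldehyde without epimerisation, and it is used at once.

Step 6
Reactants: 9 (R)-4-benzyl-3-propanoyl-1,3-thiazolidine-2-thione; 8 (2R,4E)-2,4-dimethylhept-4-enal
Product: 11 (R)-4-benzyl-3-[(2R,3S,4R,6E)-3-hydroxy-2,4,6-trimethylnon-6-enoyl]-1,3-thiazolidine-2-thione, via trichlorotitanium Z-enolate of the propanoyl thioimide 10 (not isolated)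
Conditions: TiCl4, i-Pr2NEt, N-methyl-2-pyrrolidinone, CH2Cl2, 0 °C; then 8, −78 → 0 °C
Reagents that add atoms: none
Why: The titanium-mediated Evans-syn aldol of an N-propanoyl thiazolidinethione (Crimmins aldol, non-chelated Zimmerman–Traxler transition state) lets the auxiliary fix the (2R) centre that becomes C-2′ and the syn (3S) carbinol, and this reagent control should override the modest bias of the α-methyl aldehyde.

Step 7
Reactants: 11 (R)-4-benzyl-3-[(2R,3S,4R,6E)-3-hydroxy-2,4,6-trimethylnon-6-enoyl]-1,3-thiazolidine-2-thione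
Product: 12 (R)-4-benzyl-3-[(2R,3S,4R,6E)-3-[(tert-butyldimethylsilyl)oxy]-2,4,6-trimethylnon-6-enoyl]-1,3-thiazolidine-2-thione
Conditions: t-BuMe2SiOTf, 2,6-lutidine, CH2Cl2, −78 → 0 °C
Reagents that add atoms: tert-butyldimethylsilyl trifluoromethanesulfonate, CC(C)(C)[Si](C)(C)OS(=O)(=O)C(F)(F)F
Why: Silylation of the hindered secondary alcohol with the silyl triflate masks the future C-3′ ketone as an ether, so that C-2′ stays non-acidic until the last step.

Step 8
Reactants: 12 (R)-4-benzyl-3-[(2R,3S,4R,6E)-3-[(tert-butyldimethylsilyl)oxy]-2,4,6-trimethylnon-6-enoyl]-1,3-thiazolidine-2-thione; 13 tert-butyl propanoate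
Product: 15 tert-butyl (4R,5S,6R,8E)-5-[(tert-butyldimethylsilyl)oxy]-2,4,6,8-tetramethyl-3-oxoundec-8-enoate, via lithium enolate of tert-butyl propanoate 14 (not isolated)
Conditions: 13 (3 equiv), LiN(i-Pr)2 (3 equiv), THF, −78 °C; then 12, −78 → −40 °C
Reagents that add atoms: none
Why: The N-acyl thiazolidinethione is an activated amide, so the ester enolate should displace the auxiliary in a crossed Claisen condensation; the new centre between the carbonyl groups is irrelevant because it becomes planar in step 14.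

Step 9
Reactants: 16 methyl (R)-3-hydroxy-2-methylpropanoate
Product: 17 methyl (R)-2-methyl-3-[(triethylsilyl)oxy]propanoate
Conditions: Et3SiCl, imidazole, CH2Cl2, 0 °C
Reagents that add atoms: chlorotriethylsilane, CC[Si](Cl)(CC)CC
Why: Standard silylation gives a primary triethylsilyl ether, chosen because it can later be oxidised directly to the aldehyde beside a secondary tert-butyldimethylsilyl ether.

Step 10
Reactants: 17 methyl (R)-2-methyl-3-[(triethylsilyl)oxy]propanoate
Product: 18 (R)-2-methyl-3-[(triethylsilyl)oxy]propanal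
Conditions: i-Bu2AlH, CH2Cl2, −78 °C
Reagents that add atoms: none
Why: Partial reduction of the ester stops at the aldehyde because the tetrahedral aluminium hemiacetal is stable at −78 °C, and the α-centre is not touched.

Step 11
Reactants: 18 (R)-2-methyl-3-[(triethylsilyl)oxy]propanal; 19 ethyl 2-[bis(2,2,2-trifluoroethoxy)phosphoryl]propanoate
Product: 21 ethyl (2Z,4S)-2,4-dimethyl-5-[(triethylsilyl)oxy]pent-2-enoate, via potassium carbanion of the phosphonate 20 (not isolated)
Conditions: 19, KN(SiMe3)2, 18-crown-6, THF, −78 °C; then 18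
Reagents that add atoms: none
Why: Still–Gennari olefination with the bis(trifluoroethyl) phosphonate should give the Z trisubstituted enoate under kinetic control, which places the future C-1 and C-6 cis on the C-7=C-8 bond.

Step 12
Reactants: 21 ethyl (2Z,4S)-2,4-dimethyl-5-[(triethylsilyl)oxy]pent-2-enoate
Product: 22 (2Z,4S)-N-methoxy-N,2,4-trimethyl-5-[(triethylsilyl)oxy]pent-2-enamide
Conditions: MeNH(OMe)·HCl, i-PrMgCl, THF, −20 °C
Reagents that add atoms: N,O-dimethylhydroxylamine hydrochloride, CNOC.Cl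
Why: Direct aminolysis of the ester by the magnesium amide gives the Weinreb amide with the Z alkene retained.

Step 13
Reactants: 22 (2Z,4S)-N-methoxy-N,2,4-trimethyl-5-[(triethylsilyl)oxy]pent-2-enamide
Product: 23 (4Z,6S)-4,6-dimethyl-7-[(triethylsilyl)oxy]hept-4-en-3-one
Conditions: EtMgBr, THF, 0 °C
Reagents that add atoms: ethylmagnesium bromide, CC[Mg]Br
Why: Weinreb ketone synthesis, in which the stable magnesium chelate prevents a second addition, gives the Z ethyl enone.

Step 14
Reactants: 15 tert-butyl (4R,5S,6R,8E)-5-[(tert-butyldimethylsilyl)oxy]-2,4,6,8-tetramethyl-3-oxoundec-8-enoate; 23 (4Z,6S)-4,6-dimethyl-7-[(triethylsilyl)oxy]hept-4-en-3-one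
Product: 25 6-[(2R,3S,4R,6E)-3-[(tert-butyldimethylsilyl)oxy]-4,6-dimethylnon-6-en-2-yl]-2-ethyl-5-methyl-2-[(2Z,4S)-4-methyl-5-[(triethylsilyl)oxy]pent-2-en-2-yl]-4H-1,3-dioxin-4-one, via acylketene 24 (not isolated)
Conditions: 23 (3 equiv, excess recovered), toluene, 110 °C, N2 stream to remove t-BuOH
Reagents that add atoms: none
Why: Thermolysis of a tert-butyl β-keto ester gives the α-acylketene by loss of tert-butanol, and the acylketene adds to the ketone C=O in a hetero-Diels–Alder [4+2] reaction to give the 1,3-dioxin-4-one, whose new ketal centre is formed without control and is reset in step 16.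

Step 15
Reactants: 25 the dioxinone triethylsilyl ether of step 14
Product: 26 (2S,3Z)-4-{6-[(2R,3S,4R,6E)-3-[(tert-butyldimethylsilyl)oxy]-4,6-dimethylnon-6-en-2-yl]-2-ethyl-5-methyl-4-oxo-4H-1,3-dioxin-2-yl}-2-methylpent-3-enal
Conditions: (COCl)2, DMSO, CH2Cl2, −78 °C; then 25; then Et3N, −78 → −30 °C
Reagents that add atoms: none
Why: Swern conditions cleave and oxidise a primary triethylsilyl ether directly to the aldehyde, while the secondary tert-butyldimethylsilyl ether and the dioxinone should be inert; the aldehyde is used at once.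

Step 16
Reactants: 26 the dioxinone aldehyde of step 15
Product: 29 tert-butyl{[(2R,3S,4R,6E)-2-[(1S,5S,6S)-1-ethyl-4,6,8-trimethyl-2,9-dioxabicyclo[3.3.1]nona-3,7-dien-3-yl]-4,6-dimethylnon-6-en-3-yl]oxy}dimethylsilane, via ring B oxocarbenium silyl ester 27 (not isolated), via bicyclic silyloxycarbonyl oxocarbenium ion 28 (not isolated)
Conditions: Me3SiOTf (0.2 equiv), 4 Å MS, CH2Cl2, −78 → −40 °C; then Et3N
Reagents that add atoms: none
Why: Proposed new method: Me3SiOTf silylates the lactone carbonyl of the dioxinone and the acyloxy C–O bond at the allylic ketal carbon C-1 ionises (as in the silyl triflate ionisation of alkenyl ketals), the aldehyde oxygen held cis by the Z C-7=C-8 bond then adds to C-1 and closes ring B as the six-membered cyclic oxocarbenium ion 27 (closure by O-attack on the cation), the α-carbon of the silyl β-alkoxyacrylate still bound to C-1 through O-2 attacks the oxocarbenium carbon and closes ring A by forming C-4–C-5 (6-endo, enol-endo Prins-type closure, 28), and 28 loses CO2 and Me3Si+, which returns the catalyst and puts the enol ether double bond at C-3=C-4 only. The closest known reactions are the Prins cyclisation of 1,3-dioxin-4-ones through their C-5 onto oxocarbenium ions, the Petasis–Ferrier rearrangement (an ionised O-vinyl acetal that closes a ring through carbon) and the decarboxylative aldol reaction of β-keto acids. C-1 and C-5 are set relative to the existing C-6 centre: C-1 is planar after ionisation and its ketal is re-formed reversibly, the tether can reach C-5 only on the face of ring B that carries O-2, and the cation in which this face is anti to the C-6 methyl group should cyclise faster (no gauche contact between that methyl group and the incoming C-4 with its methyl group), which gives the (1S,5S,6S) core. The step needs retention of the C-6 and C-2′ centres and a single enol ether regiochemistry; low temperature without base disfavours loss of the proton at C-6, C-2′ has no carbonyl neighbour other than the dioxinone, and decarboxylation is the only exit from 28.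

Step 17
Reactants: 29 the bicyclic silyl ether of step 16
Product: 30 (2R,3S,4R,6E)-2-[(1S,5S,6S)-1-ethyl-4,6,8-trimethyl-2,9-dioxabicyclo[3.3.1]nona-3,7-dien-3-yl]-4,6-dimethylnon-6-en-3-ol
Conditions: Bu4NF, THF, 0 °C → rt
Reagents that add atoms: none
Why: Fluoride desilylation runs under basic conditions that the acid-labile enol ether ketal should tolerate, and with no carbonyl present C-2′ cannot epimerise.

Step 18
Reactants: 30 the alcohol of step 17
Product: 31 (2S,4R,6E)-2-[(1S,5S,6S)-1-ethyl-4,6,8-trimethyl-2,9-dioxabicyclo[3.3.1]nona-3,7-dien-3-yl]-4,6-dimethylnon-6-en-3-one (CNP0232650.2)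
Conditions: Dess–Martin periodinane, pyridine, CH2Cl2, 0 °C
Reagents that add atoms: none
Why: Dess–Martin oxidation under pyridine buffer converts the secondary alcohol into the ketone without acid that would open the ketal and without base strong enough to epimerise C-2′.

## Compound list

1 | (E)-2-methylpent-2-enal | CC/C=C(\C)C=O | starting material
2 | (E)-2-methylpent-2-en-1-ol | CC/C=C(\C)CO | intermediate
3 | (E)-1-bromo-2-methylpent-2-ene | CC/C=C(\C)CBr | intermediate
4 | (S)-4-benzyl-3-propanoyl-1,3-oxazolidin-2-one | CCC(=O)N1[C@@H](Cc2ccccc2)COC1=O | starting material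
5 | sodium Z-enolate of imide 4 (formed in the flask) | C/C=C(\[O-])N1[C@@H](Cc2ccccc2)COC1=O.[Na+] | intermediate
6 | (S)-4-benzyl-3-[(2R,4E)-2,4-dimethylhept-4-enoyl]-1,3-oxazolidin-2-one | CC/C=C(\C)C[C@@H](C)C(=O)N1[C@@H](Cc2ccccc2)COC1=O | intermediate
7 | (2R,4E)-2,4-dimethylhept-4-en-1-ol | CC/C=C(\C)C[C@@H](C)CO | intermediate
8 | (2R,4E)-2,4-dimethylhept-4-enal | CC/C=C(\C)C[C@@H](C)C=O | intermediate
9 | (R)-4-benzyl-3-propanoyl-1,3-thiazolidine-2-thione | CCC(=O)N1[C@H](Cc2ccccc2)CSC1=S | starting material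
10 | trichlorotitanium Z-enolate of thioimide 9 (formed in the flask) | C/C=C(\O[Ti](Cl)(Cl)Cl)N1[C@H](Cc2ccccc2)CSC1=S | intermediate
11 | (R)-4-benzyl-3-[(2R,3S,4R,6E)-3-hydroxy-2,4,6-trimethylnon-6-enoyl]-1,3-thiazolidine-2-thione | CC/C=C(\C)C[C@@H](C)[C@H](O)[C@@H](C)C(=O)N1[C@H](Cc2ccccc2)CSC1=S | intermediate
12 | (R)-4-benzyl-3-[(2R,3S,4R,6E)-3-[(tert-butyldimethylsilyl)oxy]-2,4,6-trimethylnon-6-enoyl]-1,3-thiazolidine-2-thione | CC/C=C(\C)C[C@@H](C)[C@H](O[Si](C)(C)C(C)(C)C)[C@@H](C)C(=O)N1[C@H](Cc2ccccc2)CSC1=S | intermediate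
13 | tert-butyl propanoate | CCC(=O)OC(C)(C)C | starting material
14 | lithium enolate of tert-butyl propanoate (formed in the flask) | C/C=C(/[O-])OC(C)(C)C.[Li+] | intermediate
15 | tert-butyl (4R,5S,6R,8E)-5-[(tert-butyldimethylsilyl)oxy]-2,4,6,8-tetramethyl-3-oxoundec-8-enoate (both configurations at C-2) | CC/C=C(\C)C[C@@H](C)[C@H](O[Si](C)(C)C(C)(C)C)[C@@H](C)C(=O)C(C)C(=O)OC(C)(C)C | intermediate
16 | methyl (R)-3-hydroxy-2-methylpropanoate | COC(=O)[C@H](C)CO | starting material
17 | methyl (R)-2-methyl-3-[(triethylsilyl)oxy]propanoate | COC(=O)[C@H](C)CO[Si](CC)(CC)CC | intermediate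
18 | (R)-2-methyl-3-[(triethylsilyl)oxy]propanal | O=C[C@H](C)CO[Si](CC)(CC)CC | intermediate
19 | ethyl 2-[bis(2,2,2-trifluoroethoxy)phosphoryl]propanoate | CCOC(=O)C(C)P(=O)(OCC(F)(F)F)OCC(F)(F)F | starting material
20 | potassium carbanion of phosphonate 19 (formed in the flask) | CCOC(=O)[C-](C)P(=O)(OCC(F)(F)F)OCC(F)(F)F.[K+] | intermediate
21 | ethyl (2Z,4S)-2,4-dimethyl-5-[(triethylsilyl)oxy]pent-2-enoate | CCOC(=O)/C(C)=C\[C@H](C)CO[Si](CC)(CC)CC | intermediate
22 | (2Z,4S)-N-methoxy-N,2,4-trimethyl-5-[(triethylsilyl)oxy]pent-2-enamide | CON(C)C(=O)/C(C)=C\[C@H](C)CO[Si](CC)(CC)CC | intermediate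
23 | (4Z,6S)-4,6-dimethyl-7-[(triethylsilyl)oxy]hept-4-en-3-one | CCC(=O)/C(C)=C\[C@H](C)CO[Si](CC)(CC)CC | intermediate
24 | (4R,5S,6R,8E)-5-[(tert-butyldimethylsilyl)oxy]-2,4,6,8-tetramethylundeca-1,8-diene-1,3-dione (acylketene, formed in the flask) | CC/C=C(\C)C[C@@H](C)[C@H](O[Si](C)(C)C(C)(C)C)[C@@H](C)C(=O)C(C)=C=O | intermediate
25 | 6-[(2R,3S,4R,6E)-3-[(tert-butyldimethylsilyl)oxy]-4,6-dimethylnon-6-en-2-yl]-2-ethyl-5-methyl-2-[(2Z,4S)-4-methyl-5-[(triethylsilyl)oxy]pent-2-en-2-yl]-4H-1,3-dioxin-4-one (both configurations at the ketal carbon) | CC/C=C(\C)C[C@@H](C)[C@H](O[Si](C)(C)C(C)(C)C)[C@@H](C)C1=C(C)C(=O)OC(CC)(O1)/C(C)=C\[C@H](C)CO[Si](CC)(CC)CC | intermediate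
26 | (2S,3Z)-4-{6-[(2R,3S,4R,6E)-3-[(tert-butyldimethylsilyl)oxy]-4,6-dimethylnon-6-en-2-yl]-2-ethyl-5-methyl-4-oxo-4H-1,3-dioxin-2-yl}-2-methylpent-3-enal (both configurations at the ketal carbon) | CC/C=C(\C)C[C@@H](C)[C@H](O[Si](C)(C)C(C)(C)C)[C@@H](C)C1=C(C)C(=O)OC(CC)(O1)/C(C)=C\[C@H](C)C=O | intermediate
27 | ring B oxocarbenium triflate: 2-ethyl-3,5-dimethyl-2H-pyran-1-ium whose ketal carbon carries, through O-2, the trimethylsilyl (Z)-2-methyl-3-alkyl-acrylate arm (formed in the flask) | CC/C=C(\C)C[C@@H](C)[C@H](O[Si](C)(C)C(C)(C)C)[C@@H](C)/C(O[C@]1(CC)[O+]=C[C@@H](C)C=C1C)=C(\C)C(=O)O[Si](C)(C)C.[O-]S(=O)(=O)C(F)(F)F | intermediate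
28 | bicyclic oxocarbenium triflate with rings A and B closed, C-3=O-2 oxocarbenium and trimethylsilyl carboxylate on C-4 (formed in the flask) | CC/C=C(\C)C[C@@H](C)[C@H](O[Si](C)(C)C(C)(C)C)[C@@H](C)C1[C@@](C)(C(=O)O[Si](C)(C)C)[C@H]2O[C@@](CC)([O+]=1)C(C)=C[C@@H]2C.[O-]S(=O)(=O)C(F)(F)F | intermediate
29 | tert-butyl{[(2R,3S,4R,6E)-2-[(1S,5S,6S)-1-ethyl-4,6,8-trimethyl-2,9-dioxabicyclo[3.3.1]nona-3,7-dien-3-yl]-4,6-dimethylnon-6-en-3-yl]oxy}dimethylsilane | CC/C=C(\C)C[C@@H](C)[C@H](O[Si](C)(C)C(C)(C)C)[C@@H](C)C1=C(C)[C@H]2O[C@@](CC)(O1)C(C)=C[C@@H]2C | intermediate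
30 | (2R,3S,4R,6E)-2-[(1S,5S,6S)-1-ethyl-4,6,8-trimethyl-2,9-dioxabicyclo[3.3.1]nona-3,7-dien-3-yl]-4,6-dimethylnon-6-en-3-ol | CC/C=C(\C)C[C@@H](C)[C@H](O)[C@@H](C)C1=C(C)[C@H]2O[C@@](CC)(O1)C(C)=C[C@@H]2C | intermediate
31 | (2S,4R,6E)-2-[(1S,5S,6S)-1-ethyl-4,6,8-trimethyl-2,9-dioxabicyclo[3.3.1]nona-3,7-dien-3-yl]-4,6-dimethylnon-6-en-3-one | CC/C=C(\C)C[C@@H](C)C(=O)[C@@H](C)C1=C(C)[C@H]2O[C@@](CC)(O1)C(C)=C[C@@H]2C | target

## Step count and risks

Total step count: 18. Longest linear sequence: 13 steps (steps 1 to 8, then 14 to 18).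

**Risk 1, step 16.** The cyclic oxocarbenium ion may lose the proton at C-6 and aromatise to a pyrylium ion before the carbon–carbon bond forms, which would erase the C-6 centre. The ketal may also fail to ionise at low temperature, or the facial selectivity at C-5 may be poor.

**Risk 2, step 14.** The acylketene may dimerise or be captured too slowly by the hindered conjugated ketone, and the Z enone may isomerise at 110 °C.
Fallback, from 15, back at 25: the tert-butyl ester of 15 is cleaved with CF3CO2H in CH2Cl2 at 0 °C to the β-keto acid (4R,5S,6R,8E)-5-[(tert-butyldimethylsilyl)oxy]-2,4,6,8-tetramethyl-3-oxoundec-8-enoic acid F1. F1 is condensed at 0 °C with ketone 23 through its mixed trifluoroacetic anhydride ((CF3CO)2O, CH2Cl2), the acid-mediated dioxinone synthesis from β-keto acids and ketones, to give 25 without a free acylketene and without heating.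

**Risk 3, step 8.** Acyl transfer to the ester enolate may be slow at the hindered α-branched thioimide, with self-condensation of the enolate or β-elimination of the silyloxy group taking over.
Fallback, from 12, back at 15: 12 is reduced with i-Bu2AlH at −78 °C to the aldehyde (2R,3S,4R,6E)-3-[(tert-butyldimethylsilyl)oxy]-2,4,6-trimethylnon-6-enal F2. Addition of lithium enolate 14 gives the β-hydroxy ester tert-butyl (4S,5S,6R,8E)-5-[(tert-butyldimethylsilyl)oxy]-3-hydroxy-2,4,6,8-tetramethylundec-8-enoate F3 (mixture at C-2 and C-3), and Dess–Martin oxidation of F3 gives 15.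

Further compounds
F1 | step 14 | (4R,5S,6R,8E)-5-[(tert-butyldimethylsilyl)oxy]-2,4,6,8-tetramethyl-3-oxoundec-8-enoic acid | CC/C=C(\C)C[C@@H](C)[C@H](O[Si](C)(C)C(C)(C)C)[C@@H](C)C(=O)C(C)C(=O)O
F2 | step 8 | (2R,3S,4R,6E)-3-[(tert-butyldimethylsilyl)oxy]-2,4,6-trimethylnon-6-enal | CC/C=C(\C)C[C@@H](C)[C@H](O[Si](C)(C)C(C)(C)C)[C@@H](C)C=O
F3 | step 8 | tert-butyl (4S,5S,6R,8E)-5-[(tert-butyldimethylsilyl)oxy]-3-hydroxy-2,4,6,8-tetramethylundec-8-enoate | CC/C=C(\C)C[C@@H](C)[C@H](O[Si](C)(C)C(C)(C)C)[C@@H](C)C(O)C(C)C(=O)OC(C)(C)C
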